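**Retrosynthetic overview**
- The plan rests on flavone ring B. Its C1' carries C2 of the flavone pyranone (ring C), its C3' carries C8 of the isoflavone, and its C4' carries oxygen. This 1,3,4-pattern is what a para-oriented cycloaddition of a 2-siloxy-3-arylbutadiene with a terminal alkyne delivers.
- Cutting C1'–C2' and C5'–C6' splits the target into an isoflavone-8-yl siloxydiene and a 2-ethynylchromone (flavone rings A and C). Ring B is created as the two halves are joined.
- Diene half: all three isoflavone rings come with biochanin A. The C8–C3' bond is laid by Claisen rearrangement of the 7-O-allyl ether, with the 5-OH capped first to steer the shift to C8. Wacker oxidation, α-methylenation and silyl enol ether formation follow.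
- Alkyne half: flavone ring A comes from phloroacetophenone and ring C is closed by oxalate condensation and cyclodehydration. The ester is then taken through the alcohol and the aldehyde to the alkyne.
- Ring order: flavone ring C (step 9), then flavone ring B (step 13, aromatised in step 14). The 4'-O-silyl group is then exchanged for methyl and the four benzyl ethers are removed.

Key step: step 13

Assumption: the target is drawn without configuration at the hindered C8–C3' biaryl axis and has no stereocentre, so the axis is left uncontrolled.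

**Step 1**
Reactants: 1 biochanin A; 2 allyl bromide
Product: 3 7-(allyloxy)-5-hydroxy-3-(4-methoxyphenyl)chromen-4-one
Conditions: K2CO3 (1.2 equiv), 2 (1.05 equiv), acetone, reflux
Reagents that add atoms: none
Why: Williamson etherification, in which the unchelated and more acidic 7-OH reacts while the 5-OH stays tied to the C4 carbonyl by a hydrogen bond, so one equivalent of halide with a weak base should alkylate O7 only.

**Step 2**
Reactants: 3 7-(allyloxy)-5-hydroxy-3-(4-methoxyphenyl)chromen-4-one
Product: 4 7-(allyloxy)-5-(benzyloxy)-3-(4-methoxyphenyl)chromen-4-one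
Conditions: BnBr, K2CO3, n-Bu4NI (cat.), DMF, 70 °C
Reagents that add atoms: benzyl bromide, BrCc1ccccc1
Why: Williamson etherification under heat and iodide catalysis overcomes the chelate of the 5-OH, and capping this phenol before the rearrangement removes the hydrogen-bonded enol that would otherwise stabilise migration towards C6.

**Step 3**
Reactants: 4 7-(allyloxy)-5-(benzyloxy)-3-(4-methoxyphenyl)chromen-4-one
Product: 5 8-allyl-5-(benzyloxy)-7-hydroxy-3-(4-methoxyphenyl)chromen-4-one
Conditions: PhNEt2, 200 °C, sealed tube, Ar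
Reagents that add atoms: none
Why: Aromatic Claisen rearrangement, in which the [3,3] shift to C8 passes through a dienone that keeps the C4a=C8a bond of the 4-pyranone whereas a shift to C6 would break it, so the allyl group should arrive at C8 and rearomatisation frees the 7-OH.

**Step 4**
Reactants: 5 8-allyl-5-(benzyloxy)-7-hydroxy-3-(4-methoxyphenyl)chromen-4-one
Product: 6 8-allyl-5,7-bis(benzyloxy)-3-(4-methoxyphenyl)chromen-4-one
Conditions: BnBr, K2CO3, DMF, 50 °C
Reagents that add atoms: benzyl bromide, BrCc1ccccc1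
Why: Williamson etherification of the only free phenol gives a fully protected isoflavone ring A that tolerates the later palladium, silyl triflate, thermal and DDQ steps.

**Step 5**
Reactants: 6 8-allyl-5,7-bis(benzyloxy)-3-(4-methoxyphenyl)chromen-4-one
Product: 7 5,7-bis(benzyloxy)-3-(4-methoxyphenyl)-8-(2-oxopropyl)chromen-4-one
Conditions: PdCl2 (10 mol %), CuCl (co-catalyst), O2 (1 atm), DMF/H2O 7:1, rt
Reagents that add atoms: water, O
Why: Tsuji–Wacker oxidation, in which Markovnikov hydroxypalladation of the terminal alkene by divalent palladium and β-hydride elimination should give the methyl ketone while the benzyl ethers and the pyranone stay inert.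

**Step 6**
Reactants: 7 5,7-bis(benzyloxy)-3-(4-methoxyphenyl)-8-(2-oxopropyl)chromen-4-one
Product: 8 5,7-bis(benzyloxy)-3-(4-methoxyphenyl)-8-(3-oxobut-1-en-2-yl)chromen-4-one
Conditions: (CH2O)n, i-Pr2NH·CF3CO2H (1 equiv), CF3CO2H (10 mol %), THF, reflux
Reagents that add atoms: formaldehyde (as paraformaldehyde), C=O
Why: Mannich-type α-methylenation, in which the ketone enolises under mild acid towards the more substituted benzylic carbon, the iminium ion from formaldehyde is captured there, and the amine leaves again by β-elimination in the same operation.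

**Step 7**
Reactants: 8 5,7-bis(benzyloxy)-3-(4-methoxyphenyl)-8-(3-oxobut-1-en-2-yl)chromen-4-one
Product: 9 5,7-bis(benzyloxy)-8-[3-(tert-butyldimethylsilyloxy)buta-1,3-dien-2-yl]-3-(4-methoxyphenyl)chromen-4-one
Conditions: t-BuMe2SiOTf (1.3 equiv), Et3N (2 equiv), CH2Cl2, 0 °C; filtration through Et3N-deactivated silica
Reagents that add atoms: tert-butyldimethylsilyl triflate, CC(C)(C)[Si](C)(C)OS(=O)(=O)C(F)(F)F
Why: Soft enolisation to a silyl enol ether, in which the silyl triflate activates the ketone and triethylamine removes a proton from the methyl group, the only enolisable position left, so a single 2-siloxy-1,3-diene should form.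

**Step 8**
Reactants: 10 2,4,6-trihydroxyacetophenone
Product: 11 1-[2,4-bis(benzyloxy)-6-hydroxyphenyl]ethanone
Conditions: BnBr (2.05 equiv), K2CO3, DMF, rt
Reagents that add atoms: benzyl bromide, BrCc1ccccc1
Why: Double Williamson etherification, after which the remaining ortho-phenol is locked in a hydrogen bond to the acetyl carbonyl and is left free by a weak base and two equivalents of halide.

**Step 9**
Reactants: 11 1-[2,4-bis(benzyloxy)-6-hydroxyphenyl]ethanone; 12 diethyl oxalate
Product: 14 ethyl 5,7-bis(benzyloxy)-4-oxo-4H-chromene-2-carboxylate, via diketo ester 13 (not isolated)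
Conditions: NaOEt (4 equiv), EtOH, reflux; then HCl/EtOH to pH 1, 60 °C, short time
Reagents that add atoms: none
Why: Crossed Claisen condensation of the methyl ketone enolate with non-enolisable diethyl oxalate gives 13, whose phenol adds to the C2 ketone and loses water under acid, which is the classical chromone-2-carboxylate synthesis and closes flavone ring C as a six-membered ring.

**Step 10**
Reactants: 14 ethyl 5,7-bis(benzyloxy)-4-oxo-4H-chromene-2-carboxylate
Product: 15 5,7-bis(benzyloxy)-2-(hydroxymethyl)chromen-4-one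
Conditions: NaBH4, MeOH/THF, 0 °C
Reagents that add atoms: none
Why: Chemoselective borohydride reduction, since the ester sits on the electron-poor, oxygen-bearing C2 and is activated while the C4 carbonyl is a deactivated vinylogous ester, so the reduction should stop at the primary alcohol.

**Step 11**
Reactants: 15 5,7-bis(benzyloxy)-2-(hydroxymethyl)chromen-4-one
Product: 16 5,7-bis(benzyloxy)-4-oxo-4H-chromene-2-carbaldehyde
Conditions: Dess–Martin periodinane, CH2Cl2, 0 °C to rt
Reagents that add atoms: none
Why: Dess–Martin oxidation converts the allylic-type primary alcohol into the aldehyde without over-oxidation and without nucleophiles that could open the pyranone.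

**Step 12**
Reactants: 16 5,7-bis(benzyloxy)-4-oxo-4H-chromene-2-carbaldehyde
Product: 17 5,7-bis(benzyloxy)-2-ethynylchromen-4-one
Conditions: Me3SiCHN2 (1.2 equiv), LiN(i-Pr)2 (1.2 equiv), THF, −78 °C; add 16; −78 to 0 °C; H2O quench
Reagents that add atoms: trimethylsilyldiazomethane, C[Si](C)(C)C=[N+]=[N-]
Why: Colvin rearrangement (the silyl variant of the Seyferth–Gilbert homologation), in which the lithiated diazo compound adds at −78 °C to the aldehyde as the most electrophilic carbonyl, and loss of silanolate, loss of N2 and a 1,2-hydrogen shift give the terminal alkyne in an aprotic medium, so no alkoxide is present to add to the pyranone or to the product.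

**Step 13**
Reactants: 9 5,7-bis(benzyloxy)-8-[3-(tert-butyldimethylsilyloxy)buta-1,3-dien-2-yl]-3-(4-methoxyphenyl)chromen-4-one; 17 5,7-bis(benzyloxy)-2-ethynylchromen-4-one
Product: 18 5,7-bis(benzyloxy)-8-{5-[5,7-bis(benzyloxy)-4-oxochromen-2-yl]-2-(tert-butyldimethylsilyloxy)cyclohexa-1,4-dien-1-yl}-3-(4-methoxyphenyl)chromen-4-one
Conditions: 9 (1.5 equiv), o-xylene (0.5 M), BHT (5 mol %), 140 °C, sealed tube, Ar
Reagents that add atoms: none
Why: This is a concerted, asynchronous [4+2] cycloaddition of normal electron demand, in which the diene HOMO, raised by the siloxy group, meets the alkyne LUMO, lowered through the C2=C3–C4=O vinylogous carbonyl path of the chromone. The closest known reaction type is the Diels–Alder reaction of 2-siloxybuta-1,3-dienes with acceptor-conjugated terminal alkynes such as ynones and propiolates, which gives 1-siloxycyclohexa-1,4-dienes that are dehydrogenated to para-acyl phenol derivatives. Flavone ring B closes as a six-membered carbocycle by intermolecular cycloaddition, with the C5'–C6' bond (enol ether CH2 to alkyne CH) running ahead of the C1'–C2' bond (the other diene CH2 to the substituted alkyne carbon). No stereocentre is formed, because every new ring position is a CH2 group or an sp2 carbon. Regioselectivity is needed and is secured by the siloxy group, which places the largest HOMO coefficient on its own CH2 terminus and outweighs the aryl group, twisted out of conjugation by its two ortho oxygens, so that this terminus bonds to the electrophilic terminal alkyne carbon and O4' ends para to the chromone. Site selectivity is also needed and is secured because the linear, unhindered alkyne is far more accessible than the trisubstituted C2=C3 bonds of the two pyranones, which would lose their cyclic conjugation on reaction.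

**Step 14**
Reactants: 18 cyclohexa-1,4-diene adduct
Product: 19 5,7-bis(benzyloxy)-8-{5-[5,7-bis(benzyloxy)-4-oxochromen-2-yl]-2-(tert-butyldimethylsilyloxy)phenyl}-3-(4-methoxyphenyl)chromen-4-one
Conditions: DDQ (1.1 equiv), toluene, 0 °C to rt, dark
Reagents that add atoms: none
Why: Dehydrogenative aromatisation, in which DDQ abstracts hydride from a doubly allylic CH2 of the cyclohexa-1,4-diene and proton loss gives the benzene ring, a fast process at room temperature that leaves unactivated benzyl ethers untouched.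

**Step 15**
Reactants: 19 aryl silyl ether
Product: 20 5,7-bis(benzyloxy)-8-{5-[5,7-bis(benzyloxy)-4-oxochromen-2-yl]-2-hydroxyphenyl}-3-(4-methoxyphenyl)chromen-4-one
Conditions: n-Bu4NF (1.1 equiv), AcOH (1.1 equiv), THF, 0 °C
Reagents that add atoms: none
Why: Fluoride-mediated desilylation of an aryl silyl ether is driven by the Si–F bond, and the acetic acid buffer keeps basic species away from the base-sensitive C2 of the isoflavone.

**Step 16**
Reactants: 20 4'-phenol
Product: 21 5,7-bis(benzyloxy)-8-{5-[5,7-bis(benzyloxy)-4-oxochromen-2-yl]-2-methoxyphenyl}-3-(4-methoxyphenyl)chromen-4-one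
Conditions: MeI, K2CO3, acetone, 40 °C
Reagents that add atoms: methyl iodide, CI
Why: Williamson methylation of the only free phenol installs the 4'-methoxy group under conditions that both pyranones tolerate.

**Step 17**
Reactants: 21 tetrabenzyl ether
Product: 22 8-[5-(5,7-dihydroxy-4-oxochromen-2-yl)-2-methoxyphenyl]-5,7-dihydroxy-3-(4-methoxyphenyl)chromen-4-one (target)
Conditions: BCl3 (10 equiv), C6HMe5 (12 equiv), CH2Cl2, −78 °C; then H2O
Reagents that add atoms: none
Why: Lewis acid debenzylation with a cation scavenger, in which BCl3 coordinates the benzylic oxygens and the benzyl cations are trapped by pentamethylbenzene (Friedel–Crafts alkylation) before they can C-benzylate the phloroglucinol rings, while at −78 °C the two unchelated aryl methyl ethers and both pyranone double bonds should remain.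

**Compound list**
1 | biochanin A | COc1ccc(cc1)-c1coc2cc(O)cc(O)c2c1=O | starting material
2 | allyl bromide | C=CCBr | starting material
3 | 7-(allyloxy)-5-hydroxy-3-(4-methoxyphenyl)chromen-4-one | COc1ccc(cc1)-c1coc2cc(OCC=C)cc(O)c2c1=O | intermediate
4 | 7-(allyloxy)-5-(benzyloxy)-3-(4-methoxyphenyl)chromen-4-one | COc1ccc(cc1)-c1coc2cc(OCC=C)cc(OCc3ccccc3)c2c1=O | intermediate
5 | 8-allyl-5-(benzyloxy)-7-hydroxy-3-(4-methoxyphenyl)chromen-4-one | COc1ccc(cc1)-c1coc2c(CC=C)c(O)cc(OCc3ccccc3)c2c1=O | intermediate
6 | 8-allyl-5,7-bis(benzyloxy)-3-(4-methoxyphenyl)chromen-4-one | COc1ccc(cc1)-c1coc2c(CC=C)c(OCc3ccccc3)cc(OCc3ccccc3)c2c1=O | intermediate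
7 | 5,7-bis(benzyloxy)-3-(4-methoxyphenyl)-8-(2-oxopropyl)chromen-4-one | COc1ccc(cc1)-c1coc2c(CC(C)=O)c(OCc3ccccc3)cc(OCc3ccccc3)c2c1=O | intermediate
8 | 5,7-bis(benzyloxy)-3-(4-methoxyphenyl)-8-(3-oxobut-1-en-2-yl)chromen-4-one | COc1ccc(cc1)-c1coc2c(C(=C)C(C)=O)c(OCc3ccccc3)cc(OCc3ccccc3)c2c1=O | intermediate
9 | 5,7-bis(benzyloxy)-8-[3-(tert-butyldimethylsilyloxy)buta-1,3-dien-2-yl]-3-(4-methoxyphenyl)chromen-4-one | C=C(O[Si](C)(C)C(C)(C)C)C(=C)c1c(OCc2ccccc2)cc(OCc2ccccc2)c2c1occ(-c1ccc(OC)cc1)c2=O | intermediate
10 | 2,4,6-trihydroxyacetophenone | CC(=O)c1c(O)cc(O)cc1O | starting material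
11 | 1-[2,4-bis(benzyloxy)-6-hydroxyphenyl]ethanone | CC(=O)c1c(O)cc(OCc2ccccc2)cc1OCc1ccccc1 | intermediate
12 | diethyl oxalate | CCOC(=O)C(=O)OCC | starting material
13 | ethyl 4-[2,4-bis(benzyloxy)-6-hydroxyphenyl]-2,4-dioxobutanoate (not isolated) | CCOC(=O)C(=O)CC(=O)c1c(O)cc(OCc2ccccc2)cc1OCc1ccccc1 | intermediate
14 | ethyl 5,7-bis(benzyloxy)-4-oxo-4H-chromene-2-carboxylate | CCOC(=O)c1cc(=O)c2c(OCc3ccccc3)cc(OCc3ccccc3)cc2o1 | intermediate
15 | 5,7-bis(benzyloxy)-2-(hydroxymethyl)chromen-4-one | OCc1cc(=O)c2c(OCc3ccccc3)cc(OCc3ccccc3)cc2o1 | intermediate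
16 | 5,7-bis(benzyloxy)-4-oxo-4H-chromene-2-carbaldehyde | O=Cc1cc(=O)c2c(OCc3ccccc3)cc(OCc3ccccc3)cc2o1 | intermediate
17 | 5,7-bis(benzyloxy)-2-ethynylchromen-4-one | C#Cc1cc(=O)c2c(OCc3ccccc3)cc(OCc3ccccc3)cc2o1 | intermediate
18 | cyclohexa-1,4-diene adduct (OSi at C4', isoflavone at C3', chromone at C1') | CC(C)(C)[Si](C)(C)OC1=C(CC(=CC1)c1cc(=O)c2c(OCc3ccccc3)cc(OCc3ccccc3)cc2o1)c1c(OCc2ccccc2)cc(OCc2ccccc2)c2c1occ(-c1ccc(OC)cc1)c2=O | intermediate
19 | aromatised 4'-O-silyl tetrabenzyl biflavonoid | CC(C)(C)[Si](C)(C)Oc1ccc(cc1-c1c(OCc2ccccc2)cc(OCc2ccccc2)c2c1occ(-c1ccc(OC)cc1)c2=O)-c1cc(=O)c2c(OCc3ccccc3)cc(OCc3ccccc3)cc2o1 | intermediate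
20 | 4'-phenol tetrabenzyl biflavonoid | Oc1ccc(cc1-c1c(OCc2ccccc2)cc(OCc2ccccc2)c2c1occ(-c1ccc(OC)cc1)c2=O)-c1cc(=O)c2c(OCc3ccccc3)cc(OCc3ccccc3)cc2o1 | intermediate
21 | 4'-O-methyl tetrabenzyl biflavonoid | COc1ccc(cc1-c1c(OCc2ccccc2)cc(OCc2ccccc2)c2c1occ(-c1ccc(OC)cc1)c2=O)-c1cc(=O)c2c(OCc3ccccc3)cc(OCc3ccccc3)cc2o1 | intermediate
22 | CNP0117905.0 | COc1ccc(-c2coc3c(-c4cc(-c5cc(=O)c6c(O)cc(O)cc6o5)ccc4OC)c(O)cc(O)c3c2=O)cc1 | target

**Totals**
- Total step count: 17.
- Longest linear sequence: 12 steps (steps 1–7, then 13–17). The alkyne branch (steps 8–12) runs in parallel.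

**Steps most likely to fail**

1. **Step 13.**
- Risk: the alkyne is activated only through the vinylogous carbonyl path, and the diene carries a bulky, twisted aryl group. The cycloaddition may therefore be too slow, and thermal oligomerisation of the alkyne, protodesilylation of the diene or erosion of the para orientation may take over.
- Fallback: the cycloaddition is given up and the C8–C3' bond is made by Suzuki–Miyaura coupling of two complete halves. It sets out from 1 and 11 and comes back at 21.
- Isoflavone half: compound 1 is dibenzylated (BnBr, K2CO3, DMF, 70 °C) to 5,7-bis(benzyloxy)-3-(4-methoxyphenyl)chromen-4-one F1. This is iodinated (NIS, CF3CO2H cat., MeCN) at C8, the position preferred in 5,7-dialkoxychromones, to give 5,7-bis(benzyloxy)-8-iodo-3-(4-methoxyphenyl)chromen-4-one F2.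
- Flavone half: compound 11 undergoes Claisen–Schmidt condensation with 3-bromo-4-methoxybenzaldehyde (KOH, EtOH) to the chalcone (E)-1-[2,4-bis(benzyloxy)-6-hydroxyphenyl]-3-(3-bromo-4-methoxyphenyl)prop-2-en-1-one F3. Oxidative cyclisation (I2 cat., DMSO, 120 °C) gives 5,7-bis(benzyloxy)-2-(3-bromo-4-methoxyphenyl)chromen-4-one F4. Miyaura borylation (B2pin2, PdCl2(dppf), KOAc, dioxane, 90 °C) gives 5,7-bis(benzyloxy)-2-[4-methoxy-3-(4,4,5,5-tetramethyl-1,3,2-dioxaborolan-2-yl)phenyl]chromen-4-one F5.
- Union: coupling of F2 with F5 (Pd(PPh3)4, K2CO3, DMF/H2O, 90 °C) should give 21.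

2. **Step 12.**
- Risk: the lithiated diazo compound may attack C2 of the strongly electrophilic pyranone or open the ring, and the hydrate-prone aldehyde may decompose before homologation.
- Fallback: a phosphorus-based olefination followed by eliminations under neutral to mildly basic conditions. It sets out from 16 and comes back at 17.
- Path: dibromo-olefination (CBr4, PPh3, CH2Cl2, 0 °C) gives 5,7-bis(benzyloxy)-2-(2,2-dibromovinyl)chromen-4-one F6. Stereoselective hydrogenolysis of the trans bromide (n-Bu3SnH, Pd(PPh3)4 cat., toluene, rt) gives (Z)-5,7-bis(benzyloxy)-2-(2-bromovinyl)chromen-4-one F7. Anti-elimination of HBr with DBU (THF, rt), helped by the acidified vinylic hydrogen next to C2, should give 17.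

3. **Step 6.**
- Risk: aminomethylation may occur at the methyl side or twice, the reaction at the crowded benzylic carbon may stall, and the α-aryl enone may dimerise on prolonged heating.
- Fallback: the methylenation is moved to an aldehyde that has a single enolisable position. It sets out from 6 and comes back at 8.
- Path: Lemieux–Johnson cleavage of the allyl group (OsO4 cat., NaIO4, 2,6-lutidine, dioxane/H2O) gives 2-[5,7-bis(benzyloxy)-3-(4-methoxyphenyl)-4-oxochromen-8-yl]acetaldehyde F8. Organocatalytic α-methylenation (aq. HCHO, pyrrolidine and propionic acid, 10 mol % each, i-PrOH, 45 °C) gives 2-[5,7-bis(benzyloxy)-3-(4-methoxyphenyl)-4-oxochromen-8-yl]prop-2-enal F9.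
- Completion: 1,2-addition of MeMgBr (THF, −78 °C), where the aldehyde far outruns the vinylogous ester carbonyl, gives racemic 5,7-bis(benzyloxy)-8-(3-hydroxybut-1-en-2-yl)-3-(4-methoxyphenyl)chromen-4-one F10. Dess–Martin oxidation erases its carbinol centre and should give 8.

**Further compounds**
F1 | step 13 | 5,7-bis(benzyloxy)-3-(4-methoxyphenyl)chromen-4-one | COc1ccc(cc1)-c1coc2cc(OCc3ccccc3)cc(OCc3ccccc3)c2c1=O
F2 | step 13 | 5,7-bis(benzyloxy)-8-iodo-3-(4-methoxyphenyl)chromen-4-one | COc1ccc(cc1)-c1coc2c(I)c(OCc3ccccc3)cc(OCc3ccccc3)c2c1=O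
F3 | step 13 | (E)-1-[2,4-bis(benzyloxy)-6-hydroxyphenyl]-3-(3-bromo-4-methoxyphenyl)prop-2-en-1-one | COc1ccc(/C=C/C(=O)c2c(O)cc(OCc3ccccc3)cc2OCc2ccccc2)cc1Br
F4 | step 13 | 5,7-bis(benzyloxy)-2-(3-bromo-4-methoxyphenyl)chromen-4-one | COc1ccc(cc1Br)-c1cc(=O)c2c(OCc3ccccc3)cc(OCc3ccccc3)cc2o1
F5 | step 13 | 5,7-bis(benzyloxy)-2-[4-methoxy-3-(4,4,5,5-tetramethyl-1,3,2-dioxaborolan-2-yl)phenyl]chromen-4-one | COc1ccc(cc1B1OC(C)(C)C(C)(C)O1)-c1cc(=O)c2c(OCc3ccccc3)cc(OCc3ccccc3)cc2o1
F6 | step 12 | 5,7-bis(benzyloxy)-2-(2,2-dibromovinyl)chromen-4-one | BrC(Br)=Cc1cc(=O)c2c(OCc3ccccc3)cc(OCc3ccccc3)cc2o1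
F7 | step 12 | (Z)-5,7-bis(benzyloxy)-2-(2-bromovinyl)chromen-4-one | Br/C=C\c1cc(=O)c2c(OCc3ccccc3)cc(OCc3ccccc3)cc2o1
F8 | step 6 | 2-[5,7-bis(benzyloxy)-3-(4-methoxyphenyl)-4-oxochromen-8-yl]acetaldehyde | COc1ccc(cc1)-c1coc2c(CC=O)c(OCc3ccccc3)cc(OCc3ccccc3)c2c1=O
F9 | step 6 | 2-[5,7-bis(benzyloxy)-3-(4-methoxyphenyl)-4-oxochromen-8-yl]prop-2-enal | COc1ccc(cc1)-c1coc2c(C(=C)C=O)c(OCc3ccccc3)cc(OCc3ccccc3)c2c1=O
F10 | step 6 | rac-5,7-bis(benzyloxy)-8-(3-hydroxybut-1-en-2-yl)-3-(4-methoxyphenyl)chromen-4-one | COc1ccc(cc1)-c1coc2c(C(=C)C(C)O)c(OCc3ccccc3)cc(OCc3ccccc3)c2c1=O
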